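## Structural features

The target joins two unlike halves through a saturated two-carbon link. One half is a 1,2-dioxane (O1, O2, C3–C6). The other is a 5,5-dimethyl-hexahydronaphthalene in which ring A and ring B share the tetrasubstituted alkene C4a=C8a. C3 carries the propanoic acid chain, so C2 (methyl-bearing) and C3 (peroxide-bearing) are neighbouring stereocentres in an anti relationship. C6 is a quaternary, oxygen-bearing stereocentre across the ring from C3, with the C3 side chain and the C6 tether (C1'–C2'–C3') on the same face; all three centres are S. The tether ends in an exocyclic trisubstituted alkene (C3'=C2 of ring A). Its Z geometry puts the chain next to the isolated ring methylene C1 and away from the C3–C4 arm. The two arms differ only three atoms away from the alkene, so neither thermodynamics nor an olefination of a ring A ketone can tell them apart. Fragile features are the O–O bond (low-valent metals, hydrides, hydrogenation catalysts), H–C3 and the α-hydrogen at C2 (base-induced Kornblum–DeLaMare cleavage, β-elimination of the peroxide), and the skipped diene with its doubly allylic C1 methylene (acid, quinone oxidants, radical chains). The real difficulties are the exocyclic alkene geometry, the configuration of the tertiary peroxide carbon C6 relative to C2/C3, and a union of the halves that the peroxide survives. The key step uses the C4–C4a bond of ring A, between the sp3 methylene C4 and the alkene carbon C4a next to the gem-dimethyl carbon C5. An alkyl–alkenyl coupling there closes ring A on a precursor whose alkene geometry was already fixed in an open chain.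

## Logic of the disconnections

**33 to 31 (through 32).** The last changes are the O–CH3 bond of a methyl ester and two C–H bonds at C1' and C2'. The acid is masked because the union needs a carbanion. The extra alkene is accepted because C1' sits on the quaternary C6, where no substitution chemistry is possible. The forward steps must hydrolyse without enolising C2 and must saturate only the disubstituted alkene without touching O–O.

**31 to 17 and 30.** The C1'=C2' bond is cut. An aldehyde on C6 has no α-hydrogen, and placing the carbanion on the hydrocarbon half keeps every carbanion away from the β-position of the peroxide. The gain is two halves of similar size: one holds all stereocentres and no alkene, the other holds all alkenes and no stereocentre. The olefination must run cold with one equivalent of base and must keep the geometry of the allylic sulfone.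

**17 to 14 (through 16 and 15).** The C–S bond, the two S–O bonds and the O–Si bond are cut. This reduces the sulfone to a protected allylic alcohol. The sulfur must be introduced by direct SN2 at the primary allylic carbon and oxidised without attack on the alkenes.

**14 to 12 (through 13).** The C4–C4a bond of ring A is cut, which opens the bicycle to a monocyclic iodo enol triflate. The exocyclic alkene becomes an acyclic trisubstituted alkene whose two arms are now chemically different (iodoethyl against cyclohexenylmethyl). The forward step must couple a primary alkyl metal with a hindered tetrasubstituted triflate without forming any allyl metal species.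

**12 to 9 (through 11 and 10).** The carbon–iodine bond, one O–Si bond and the enol O–S bond are cut. The ring-fusion alkene is traced back to a ketone that can enolise in one direction only. The demand is a clean removal of one silyl group in the presence of the other.

**9 to 8 and 7.** The bond between the ketone α-carbon and the allylic methylene (the future C8a–C1 bond) is cut. Ring B with its gem-dimethyl group is then a catalogue ketone. The allylic bromide must react by SN2 without loss of geometry.

**7 to 3 and 4 (through 6 and 5); 3 to 1 and 2.** The trisubstituted C=C bond and the bond from the α-carbon to the silyloxyethyl arm are cut. A Z-selective phosphonate olefination must place the silyloxymethyl group cis to the ester, because the ester carbon becomes C1 of ring A.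

**30 to 26 (through 29, 28 and 27).** The formyl carbon is traced to a vicinal diol (one C–C bond cut in the forward sense), and C1 to a vinyl group. Both masks are inert to the peroxide-forming chemistry. The vinyl group must be converted while the C2 stereocentre passes through an aldehyde.

**26 to 24 (through 25).** Both C–O bonds of the peroxide are cut: O2–C3 to a secondary sulfonate and O1–C6 to a tertiary epoxide carbon. Each bond then forms with inversion from a centre made by reliable asymmetric chemistry. The forward step needs a stereospecific perhydrolysis at the tertiary carbon and a 6-exo ring closure that outruns elimination.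

**24 to 21 (through 23 and 22).** The epoxide oxygen, the mesyl group and the acetate are removed in the backward sense. The epoxidation must be reagent-controlled, and the C3 oxygen must be masked before the epoxide exists.

**21 to 19 and 20; 19 to 18.** The C2–C3 bond is cut (crotyl addition to an aldehyde), and the aldehyde is traced to the distal alkene of an acyclic terpene acetate. A Z-crotyl reagent with reagent-controlled facial selectivity and a chemoselective alkene cleavage are required.

## Other disconnections considered

**Alternative 1:** The cut removes both C–O bonds of the dioxane at once (O2–C3 and O1–C6). In the forward sense singlet oxygen would add across the ring diene of acetonide A2, on the face away from the dioxolane, to give the bicyclic endoperoxide A1. Diimide reduction of the remaining ring alkene, removal of the acetonide and cleavage of the diol bridge would then give the cis-3,6-diformyl dioxane A4.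
- In favour: the two C–O bonds form suprafacially in one step, so the cis relation of the carbon substituents at C3 and C6 is built in. C6 is made without substitution at a tertiary carbon. On both points, and in the number of steps to the peroxide core, this alternative is better than the chosen plan.
- Against: A4 has two aldehydes on peroxide-bearing carbons that must be told apart. The aldehyde carbon at C3 must become C2 with a methyl group, a carboxyl group and a defined configuration, and no dependable reaction does that next to a peroxide. The chosen plan sets C2 and C3 together before any O–O bond exists.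
- Absolute configuration: by CIP bookkeeping A1 has the C3/C6 configuration of the target, but A2 is the mirror image of the acetonide that the dioxygenase-derived diol A3 (1S,2R) would give. The natural series would lead to the antipodal core. This would have to be settled first.
- Comparison: the alternative is the cleaner mechanism for the O–O ring, and it is weaker on overall stereocontrol and on the steps after ring formation. It is silent on the hydrocarbon half and could be combined with the ring A closure used here.

**Alternative 2:** The cut removes the C1–C2 bond of ring A and the C2'–C3' bond in one operation. Pd(PPh3)4 (zerovalent palladium) would ionise the allylic acetate A6. The allyl terminus would add syn across the tethered alkyne to close ring A, and the resulting alkenylpalladium would be captured by the alkylborane A7 to give A5 (identical with 32).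
- In favour: syn carbopalladation places palladium, and then the chain, cis to C1, so the geometry is set by mechanism. On this point it equals the chosen plan. It closes ring A and joins the halves in one step and needs no sulfone, no extra alkene and no diimide step. Step economy in the hydrocarbon half and the endgame is better.
- Against: the peroxide must survive hydroboration and then a hot, basic coupling with zerovalent palladium and phosphine. In the chosen plan palladium and zinc never meet the O–O bond. The cascade also has more branch points: direct allyl–alkyl coupling, β-hydride elimination, and the regiochemistry of the allyl terminus, on which the position of the C4a=C8a alkene depends.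
- Comparison: both routes use palladium to form a ring A bond. The chosen plan does it on a peroxide-free substrate with one defined organometallic partner. The alternative still needs an equally demanding stereocontrolled peroxide half.

**Alternative 3:** The cut is the C4=C5 bond of a dihydrodioxine. The second-generation Grubbs catalyst would join the two vinyl groups of the acyclic peroxide A9 to give A8.
- In favour: metathesis closes the ring without base or nucleophile and tolerates dialkyl peroxides, so the ring-forming event is short and mild. On the tertiary centre the two plans are equal, since A9 needs an enantiopure tertiary allylic peroxide.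
- Against: C3 arrives as an acetal carbon of either configuration. C3 and C2 must then be made by replacing the ethoxy group with a propionate enolate equivalent through a peroxycarbenium ion. Facial control relative to C6 and simple diastereoselection at C2 are both uncertain, and the allylic cation can also be attacked at C5.
- Further costs: the ring alkene still has to be reduced with diimide, so the alternative does not save the chosen plan's diimide step. The C6 arm ends at C2' with oxygen, so the link to ring A would be an sp3–sp2 coupling beside the peroxide or an olefination that forms the trisubstituted alkene without geometric control.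
- Comparison: equal or better in ring-forming step economy, lower in stereochemical security.

Key step: step 9

Remark: locants follow the target (dioxane O1, O2, C3–C6; acid chain C1, C2; tether C1'–C3'; hexahydronaphthalene C1–C8a). The allylic oxygen is carried as a tert-butyldiphenylsilyl ether, so that no quinone oxidant meets the skipped diene. Assumption: the new disubstituted alkene of 31 is drawn E; either geometry serves, because step 23 saturates that bond.

## Steps

Step 1
Reactants: 1 methyl bis(2,2,2-trifluoroethyl)phosphonoacetate; 2 tert-butyl(2-iodoethoxy)dimethylsilane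
Product: 3 methyl 2-[bis(2,2,2-trifluoroethoxy)phosphoryl]-4-[(tert-butyldimethylsilyl)oxy]butanoate (racemic)
Conditions: NaH, DMF, 0 °C; then 2, rt → 50 °C
Reagents that add atoms: none
Why: Alkylation of the stabilised phosphonoacetate anion at carbon by SN2 on the primary iodide (malonate-type alkylation); an excess of 1 limits double alkylation, and the stereocentre formed here disappears in step 2.

Step 2
Reactants: 3 methyl 2-[bis(2,2,2-trifluoroethoxy)phosphoryl]-4-[(tert-butyldimethylsilyl)oxy]butanoate; 4 (tert-butyldiphenylsilyloxy)acetaldehyde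
Product: 5 methyl (2Z)-4-[(tert-butyldiphenylsilyl)oxy]-2-{2-[(tert-butyldimethylsilyl)oxy]ethyl}but-2-enoate
Conditions: KN(SiMe3)2, 18-crown-6, THF, −78 °C; then 4
Reagents that add atoms: none
Why: Still–Gennari variant of the Horner–Wadsworth–Emmons reaction: with the trifluoroethyl phosphonate and a crown-ether-separated potassium ion the first adduct collapses faster than it equilibrates, so the aldehyde residue ends cis to the ester and the Z-enoate should dominate. This geometry becomes the exocyclic geometry of ring A.

Step 3
Reactants: 5 methyl (2Z)-4-[(tert-butyldiphenylsilyl)oxy]-2-{2-[(tert-butyldimethylsilyl)oxy]ethyl}but-2-enoate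
Product: 6 (2Z)-4-[(tert-butyldiphenylsilyl)oxy]-2-{2-[(tert-butyldimethylsilyl)oxy]ethyl}but-2-en-1-ol
Conditions: iBu2AlH, CH2Cl2, −78 °C
Reagents that add atoms: none
Why: 1,2-Reduction of the enoate to the allylic alcohol by the aluminium hydride at low temperature; silyl ethers and alkene geometry are not touched.

Step 4
Reactants: 6 (2Z)-4-[(tert-butyldiphenylsilyl)oxy]-2-{2-[(tert-butyldimethylsilyl)oxy]ethyl}but-2-en-1-ol
Product: 7 (2Z)-1-bromo-4-[(tert-butyldiphenylsilyl)oxy]-2-{2-[(tert-butyldimethylsilyl)oxy]ethyl}but-2-ene
Conditions: CBr4, PPh3, 2,6-lutidine, CH2Cl2, 0 °C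
Reagents that add atoms: carbon tetrabromide, BrC(Br)(Br)Br
Why: Appel bromination, SN2 at the primary allylic carbon; cold, buffered conditions keep the Z geometry and the silyl ethers, and 7 is used at once.

Step 5
Reactants: 8 2,2-dimethylcyclohexanone; 7 (2Z)-1-bromo-4-[(tert-butyldiphenylsilyl)oxy]-2-{2-[(tert-butyldimethylsilyl)oxy]ethyl}but-2-ene
Product: 9 6-[(2E)-4-[(tert-butyldiphenylsilyl)oxy]-2-{2-[(tert-butyldimethylsilyl)oxy]ethyl}but-2-en-1-yl]-2,2-dimethylcyclohexan-1-one (racemic at C6)
Conditions: LiN(iPr)2, THF, −78 °C; then 7, DMPU, −78 → −20 °C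
Reagents that add atoms: none
Why: Ketone enolate alkylation: 8 can be deprotonated only at C6 because C2 is quaternary, so a single lithium enolate forms and is alkylated by SN2 at the primary allylic bromide. The new stereocentre is racemic and is removed in step 6.

Step 6
Reactants: 9 6-[(2E)-4-[(tert-butyldiphenylsilyl)oxy]-2-{2-[(tert-butyldimethylsilyl)oxy]ethyl}but-2-en-1-yl]-2,2-dimethylcyclohexan-1-one
Product: 10 2-[(2E)-4-[(tert-butyldiphenylsilyl)oxy]-2-{2-[(tert-butyldimethylsilyl)oxy]ethyl}but-2-en-1-yl]-6,6-dimethylcyclohex-1-en-1-yl trifluoromethanesulfonate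
Conditions: KN(SiMe3)2, THF, −78 → 0 °C; then PhNTf2, −78 °C → rt
Reagents that add atoms: N-phenylbis(trifluoromethanesulfonimide), FC(F)(F)S(=O)(=O)N(c1ccccc1)S(=O)(=O)C(F)(F)F
Why: Enol triflate formation: the only remaining α-hydrogen gives the tetrasubstituted potassium enolate, which is sulfonylated on oxygen by the triflimide; this fixes the future C4a=C8a alkene without isomers.

Step 7
Reactants: 10 2-[(2E)-4-[(tert-butyldiphenylsilyl)oxy]-2-{2-[(tert-butyldimethylsilyl)oxy]ethyl}but-2-en-1-yl]-6,6-dimethylcyclohex-1-en-1-yl trifluoromethanesulfonate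
Product: 11 2-[(2E)-4-[(tert-butyldiphenylsilyl)oxy]-2-(2-hydroxyethyl)but-2-en-1-yl]-6,6-dimethylcyclohex-1-en-1-yl trifluoromethanesulfonate
Conditions: PPTS, MeOH, rt
Reagents that add atoms: none
Why: Acid-catalysed methanolysis cleaves the primary tert-butyldimethylsilyl ether much faster than the bulkier tert-butyldiphenylsilyl ether; the enol triflate tolerates the mild acid.

Step 8
Reactants: 11 2-[(2E)-4-[(tert-butyldiphenylsilyl)oxy]-2-(2-hydroxyethyl)but-2-en-1-yl]-6,6-dimethylcyclohex-1-en-1-yl trifluoromethanesulfonate
Product: 12 2-[(2E)-4-[(tert-butyldiphenylsilyl)oxy]-2-(2-iodoethyl)but-2-en-1-yl]-6,6-dimethylcyclohex-1-en-1-yl trifluoromethanesulfonate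
Conditions: I2, PPh3, imidazole, CH2Cl2, 0 °C
Reagents that add atoms: iodine, II
Why: Appel-type iodination (Garegg–Samuelsson conditions) of the primary alcohol by SN2; neutral conditions spare the enol triflate and the silyl ether.

Step 9
Reactants: 12 2-[(2E)-4-[(tert-butyldiphenylsilyl)oxy]-2-(2-iodoethyl)but-2-en-1-yl]-6,6-dimethylcyclohex-1-en-1-yl trifluoromethanesulfonate
Product: 14 tert-butyl{2-[(2Z)-5,5-dimethyl-3,4,5,6,7,8-hexahydronaphthalen-2(1H)-ylidene]ethoxy}diphenylsilane, via alkylzinc iodide 13 (not isolated)
Conditions: Zn dust (activated with BrCH2CH2Br and Me3SiCl), LiCl, THF, 40 °C; then slow addition to Pd(dppf)Cl2 (5 mol %), THF, 60 °C, 0.01 M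
Reagents that add atoms: zinc, [Zn] (present only in 13)
Why: Zinc, solubilised by LiCl, inserts into the primary carbon–iodine bond of 12 to give the alkylzinc iodide 13, which is inert towards the enol triflate, the silyl ether and the alkene. Pd(dppf)Cl2 (divalent palladium) is reduced in the flask to zerovalent palladium, which adds oxidatively to the C–O bond of the triflate; transmetalation from zinc and reductive elimination then join C4 to C4a. The closest known reaction type is the Negishi coupling of alkylzinc halides with alkenyl triflates, here run within one molecule. Ring A closes as a six-membered ring by reductive elimination from a seven-membered alkyl(alkenyl)palladacycle; this is not an ionic closure, so no Baldwin constraint applies, and slow addition at high dilution favours it over oligomerisation. No stereocentre is formed. The position of the ring-fusion alkene is secured because the triflate marks C4a=C8a and ketone 9 had only one enolisable carbon. The exocyclic geometry set in step 2 is secured because zinc sits on a homoallylic carbon and no allyl metal intermediate can form. Reductive elimination must outrun β-hydride elimination, which the wide bite angle of dppf should ensure.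

Step 10
Reactants: 14 tert-butyl{2-[(2Z)-5,5-dimethyl-3,4,5,6,7,8-hexahydronaphthalen-2(1H)-ylidene]ethoxy}diphenylsilane
Product: 15 2-[(2Z)-5,5-dimethyl-3,4,5,6,7,8-hexahydronaphthalen-2(1H)-ylidene]ethan-1-ol
Conditions: Bu4NF, THF, 0 °C → rt
Reagents that add atoms: none
Why: Fluoride-induced desilylation; with a silyl ether at this position the skipped diene of 14, with its doubly allylic methylene, never meets a quinone oxidant or an acid.

Step 11
Reactants: 15 2-[(2Z)-5,5-dimethyl-3,4,5,6,7,8-hexahydronaphthalen-2(1H)-ylidene]ethan-1-ol
Product: 16 5-({2-[(2Z)-5,5-dimethyl-3,4,5,6,7,8-hexahydronaphthalen-2(1H)-ylidene]ethyl}sulfanyl)-1-phenyl-1H-tetrazole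
Conditions: 1-phenyl-1H-tetrazole-5-thiol, PPh3, DIAD, THF, 0 °C
Reagents that add atoms: 1-phenyl-1H-tetrazole-5-thiol, Sc1nnnn1-c1ccccc1
Why: Mitsunobu thioetherification: the activated primary allylic alcohol is displaced by the acidic thiol in an SN2 reaction at the unhindered terminus, so the alkene neither shifts nor isomerises.

Step 12
Reactants: 16 5-({2-[(2Z)-5,5-dimethyl-3,4,5,6,7,8-hexahydronaphthalen-2(1H)-ylidene]ethyl}sulfanyl)-1-phenyl-1H-tetrazole
Product: 17 5-({2-[(2Z)-5,5-dimethyl-3,4,5,6,7,8-hexahydronaphthalen-2(1H)-ylidene]ethyl}sulfonyl)-1-phenyl-1H-tetrazole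
Conditions: (NH4)6Mo7O24·4H2O (10 mol %), 30% H2O2, EtOH, 0 °C → rt
Reagents that add atoms: hydrogen peroxide, OO
Why: Molybdate-catalysed oxidation of the sulfide to the sulfone with hydrogen peroxide; sulfur is oxidised much faster than the alkenes, and the low temperature limits reversible [2,3]-shift of the intermediate allylic sulfoxide, which could erode the alkene geometry.

Step 13
Reactants: 18 geranyl acetate
Product: 19 (2E)-3-methyl-6-oxohex-2-en-1-yl acetate
Conditions: O3 (one equivalent), CH2Cl2, −78 °C; then Me2S, −78 °C → rt
Reagents that add atoms: ozone, [O-][O+]=O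
Why: Chemoselective ozonolysis: the distal trisubstituted alkene is the more electron-rich one because the allylic acetate deactivates the C2 alkene, so one equivalent of ozone followed by reduction of the ozonide with the sulfide should give the aldehyde. The end point is followed closely to avoid double cleavage.

Step 14
Reactants: 19 (2E)-3-methyl-6-oxohex-2-en-1-yl acetate; 20 cis-but-2-ene
Product: 21 (2E,6R,7R)-6-hydroxy-3,7-dimethylnona-2,8-dien-1-yl acetate
Conditions: 20, KOtBu, BuLi, THF, −78 → −45 °C; (−)-Ipc2BOMe, −78 °C; BF3·OEt2; then 19, −78 °C; NaBO3·4H2O, THF/H2O, rt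
Reagents that add atoms: none
Why: Brown crotylboration through a closed chair transition state: the Z-crotyl geometry gives the syn relationship, and the isopinocampheyl groups of the (+)-α-pinene series direct addition to the Si face of the aldehyde. This sets the carbinol carbon (future C3) and the methyl-bearing carbon (future C2), both R in 21; the perborate work-up oxidises the borinate without hydrolysing the acetate.

Step 15
Reactants: 21 (2E,6R,7R)-6-hydroxy-3,7-dimethylnona-2,8-dien-1-yl acetate
Product: 22 (2E,6R,7R)-6-[(methanesulfonyl)oxy]-3,7-dimethylnona-2,8-dien-1-yl acetate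
Conditions: MsCl, Et3N, CH2Cl2, 0 °C
Reagents that add atoms: methanesulfonyl chloride, CS(=O)(=O)Cl
Why: Sulfonylation of the secondary alcohol with retention; the mesylate is the leaving group for the later ring closure and also stops this oxygen from opening the epoxide made in step 17.

Step 16
Reactants: 22 (2E,6R,7R)-6-[(methanesulfonyl)oxy]-3,7-dimethylnona-2,8-dien-1-yl acetate
Product: 23 (3R,4R,7E)-9-hydroxy-3,7-dimethylnona-1,7-dien-4-yl methanesulfonate
Conditions: K2CO3 (0.2 equiv), MeOH, 0 °C
Reagents that add atoms: none
Why: Transesterification of the primary allylic acetate with methanol under mild carbonate catalysis; the secondary mesylate is inert at 0 °C.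

Step 17
Reactants: 23 (3R,4R,7E)-9-hydroxy-3,7-dimethylnona-1,7-dien-4-yl methanesulfonate
Product: 24 (3R,4R)-6-[(2S,3S)-3-(hydroxymethyl)-2-methyloxiran-2-yl]-3-methylhex-1-en-4-yl methanesulfonate
Conditions: Ti(OiPr)4 (10 mol %), L-(+)-diethyl tartrate, tBuOOH, 4 Å molecular sieves, CH2Cl2, −20 °C
Reagents that add atoms: tert-butyl hydroperoxide, CC(C)(C)OO
Why: Sharpless asymmetric epoxidation of the E-trisubstituted allylic alcohol; with the L-(+)-tartrate the titanium complex delivers oxygen to the face that gives the (2S,3S)-epoxy alcohol, under reagent control and independent of the remote centres. The isolated terminal alkene is not a substrate, and the tertiary epoxide carbon is the future C6.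

Step 18
Reactants: 24 (3R,4R)-6-[(2S,3S)-3-(hydroxymethyl)-2-methyloxiran-2-yl]-3-methylhex-1-en-4-yl methanesulfonate
Product: 26 (1S)-1-{(3R,6S)-6-[(2R)-but-3-en-2-yl]-3-methyl-1,2-dioxan-3-yl}ethane-1,2-diol, via tertiary hydroperoxide 25 (not isolated)
Conditions: H2O2 (ethereal, excess), H3PMo12O40 (5 mol %), Et2O, 0 °C → rt; aqueous wash, solvent switch to THF; KOtBu (1.0 equiv), 18-crown-6, 0 °C
Reagents that add atoms: hydrogen peroxide, OO
Why: Acid-catalysed perhydrolysis of the epoxy alcohol: hydrogen peroxide attacks the tertiary, more cation-stabilising carbon from the side opposite to the epoxide oxygen, so C6 is set by inversion of the Sharpless centre. One equivalent of base then forms the peroxy anion, which displaces the secondary mesylate in a 6-exo-tet SN2 reaction with inversion at C3 (peroxide alkylation), giving the dioxane with the C3 and C6 carbon chains cis.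

Step 19
Reactants: 26 (1S)-1-{(3R,6S)-6-[(2R)-but-3-en-2-yl]-3-methyl-1,2-dioxan-3-yl}ethane-1,2-diol
Product: 28 (2S)-2-{(3S,6R)-6-[(1S)-1,2-dihydroxyethyl]-6-methyl-1,2-dioxan-3-yl}propanoic acid, via aldehyde 27 (not isolated)
Conditions: O3, CH2Cl2, −78 °C; Me2S; then NaClO2, NaH2PO4, 2-methyl-2-butene, tBuOH/H2O, 0 °C
Reagents that add atoms: ozone, [O-][O+]=O; sodium chlorite, [Na+].[O-]Cl=O
Why: Ozonolysis of the only alkene to the aldehyde and immediate Pinnick oxidation to the acid; telescoping and the buffered chlorite conditions keep the epimerisable, β-peroxy aldehyde 27 away from base and silica. The O–O bond and the diol are inert to ozone, the sulfide and chlorite.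

Step 20
Reactants: 28 (2S)-2-{(3S,6R)-6-[(1S)-1,2-dihydroxyethyl]-6-methyl-1,2-dioxan-3-yl}propanoic acid
Product: 29 methyl (2S)-2-{(3S,6R)-6-[(1S)-1,2-dihydroxyethyl]-6-methyl-1,2-dioxan-3-yl}propanoate
Conditions: Me3SiCHN2, MeOH/toluene, 0 °C
Reagents that add atoms: (trimethylsilyl)diazomethane, C[Si](C)(C)C=[N+]=[N-]
Why: Methyl ester formation with the silylated diazomethane in methanol under neutral conditions; no base or acid touches the peroxide or C2.

Step 21
Reactants: 29 methyl (2S)-2-{(3S,6R)-6-[(1S)-1,2-dihydroxyethyl]-6-methyl-1,2-dioxan-3-yl}propanoate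
Product: 30 methyl (2S)-2-[(3S,6R)-6-formyl-6-methyl-1,2-dioxan-3-yl]propanoate
Conditions: NaIO4, THF/pH 7 buffer, 0 °C
Reagents that add atoms: none
Why: Periodate cleavage of the vicinal diol (Malaprade reaction) releases the aldehyde on C6 and formaldehyde; the aldehyde has no α-hydrogen and the dialkyl peroxide is inert to periodate.

Step 22
Reactants: 17 5-({2-[(2Z)-5,5-dimethyl-3,4,5,6,7,8-hexahydronaphthalen-2(1H)-ylidene]ethyl}sulfonyl)-1-phenyl-1H-tetrazole; 30 methyl (2S)-2-[(3S,6R)-6-formyl-6-methyl-1,2-dioxan-3-yl]propanoate
Product: 31 methyl (2S)-2-{(3S,6R)-6-[(1E,3Z)-3-(5,5-dimethyl-3,4,5,6,7,8-hexahydronaphthalen-2(1H)-ylidene)prop-1-en-1-yl]-6-methyl-1,2-dioxan-3-yl}propanoate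
Conditions: 17, KN(SiMe3)2 (1.0 equiv), DME, −78 °C, 15 min; then 30, −78 °C → rt
Reagents that add atoms: none
Why: Julia–Kocienski olefination: the allylic sulfonyl anion adds to the non-enolisable aldehyde, the alkoxide attacks the tetrazole (Smiles rearrangement), and sulfur dioxide and the tetrazolone salt are expelled to give the diene. The weakly basic sulfonyl anion is formed first with one equivalent of base, so neither the ester α-hydrogen nor H–C3 should be attacked; the geometry of the new alkene is irrelevant and that of the trisubstituted alkene is retained.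

Step 23
Reactants: 31 methyl (2S)-2-{(3S,6R)-6-[(1E,3Z)-3-(5,5-dimethyl-3,4,5,6,7,8-hexahydronaphthalen-2(1H)-ylidene)prop-1-en-1-yl]-6-methyl-1,2-dioxan-3-yl}propanoate
Product: 32 methyl (2S)-2-{(3S,6S)-6-[(3Z)-3-(5,5-dimethyl-3,4,5,6,7,8-hexahydronaphthalen-2(1H)-ylidene)propyl]-6-methyl-1,2-dioxan-3-yl}propanoate
Conditions: KO2CN=NCO2K, AcOH, CH2Cl2/MeOH, 0 °C → rt, reagent added in portions
Reagents that add atoms: none
Why: Diimide transfers two hydrogens in a concerted syn fashion to the least substituted alkene; the disubstituted C1'=C2' bond reacts much faster than the trisubstituted and tetrasubstituted alkenes, and diimide does not cleave O–O bonds. Conversion is followed so that the reaction is stopped before the exocyclic alkene is touched.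

Step 24
Reactants: 32 methyl (2S)-2-{(3S,6S)-6-[(3Z)-3-(5,5-dimethyl-3,4,5,6,7,8-hexahydronaphthalen-2(1H)-ylidene)propyl]-6-methyl-1,2-dioxan-3-yl}propanoate
Product: 33 (2S)-2-{(3S,6S)-6-[(3Z)-3-(5,5-dimethyl-3,4,5,6,7,8-hexahydronaphthalen-2(1H)-ylidene)propyl]-6-methyl-1,2-dioxan-3-yl}propanoic acid
Conditions: LiOH, THF/MeOH/H2O, 0 °C → rt; then 0.5 M HCl to pH 3, 0 °C
Reagents that add atoms: lithium hydroxide, [Li+].[OH-]
Why: Saponification by hydroxide attack at the ester carbonyl (acyl–oxygen cleavage) at low temperature, then careful acidification; attack at the carbonyl is faster than enolisation at C2, so the anti C2/C3 relationship and the peroxide should survive.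

## Compound list

1 | methyl bis(2,2,2-trifluoroethyl)phosphonoacetate | COC(=O)CP(=O)(OCC(F)(F)F)OCC(F)(F)F | starting material
2 | tert-butyl(2-iodoethoxy)dimethylsilane | CC(C)(C)[Si](C)(C)OCCI | starting material
3 | methyl 2-[bis(2,2,2-trifluoroethoxy)phosphoryl]-4-[(tert-butyldimethylsilyl)oxy]butanoate (racemic) | COC(=O)C(CCO[Si](C)(C)C(C)(C)C)P(=O)(OCC(F)(F)F)OCC(F)(F)F | intermediate
4 | (tert-butyldiphenylsilyloxy)acetaldehyde | O=CCO[Si](c1ccccc1)(c1ccccc1)C(C)(C)C | starting material
5 | methyl (2Z)-4-[(tert-butyldiphenylsilyl)oxy]-2-{2-[(tert-butyldimethylsilyl)oxy]ethyl}but-2-enoate | COC(=O)/C(CCO[Si](C)(C)C(C)(C)C)=C\CO[Si](c1ccccc1)(c1ccccc1)C(C)(C)C | intermediate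
6 | (2Z)-4-[(tert-butyldiphenylsilyl)oxy]-2-{2-[(tert-butyldimethylsilyl)oxy]ethyl}but-2-en-1-ol | OC/C(CCO[Si](C)(C)C(C)(C)C)=C\CO[Si](c1ccccc1)(c1ccccc1)C(C)(C)C | intermediate
7 | (2Z)-1-bromo-4-[(tert-butyldiphenylsilyl)oxy]-2-{2-[(tert-butyldimethylsilyl)oxy]ethyl}but-2-ene | BrC/C(CCO[Si](C)(C)C(C)(C)C)=C\CO[Si](c1ccccc1)(c1ccccc1)C(C)(C)C | intermediate
8 | 2,2-dimethylcyclohexanone | CC1(C)CCCCC1=O | starting material
9 | 6-[(2E)-4-[(tert-butyldiphenylsilyl)oxy]-2-{2-[(tert-butyldimethylsilyl)oxy]ethyl}but-2-en-1-yl]-2,2-dimethylcyclohexan-1-one (racemic at C6) | O=C1C(C/C(CCO[Si](C)(C)C(C)(C)C)=C\CO[Si](c2ccccc2)(c2ccccc2)C(C)(C)C)CCCC1(C)C | intermediate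
10 | 2-[(2E)-4-[(tert-butyldiphenylsilyl)oxy]-2-{2-[(tert-butyldimethylsilyl)oxy]ethyl}but-2-en-1-yl]-6,6-dimethylcyclohex-1-en-1-yl trifluoromethanesulfonate | CC(C)(C)[Si](c1ccccc1)(c1ccccc1)OC/C=C(/CCO[Si](C)(C)C(C)(C)C)CC1=C(OS(=O)(=O)C(F)(F)F)C(C)(C)CCC1 | intermediate
11 | 2-[(2E)-4-[(tert-butyldiphenylsilyl)oxy]-2-(2-hydroxyethyl)but-2-en-1-yl]-6,6-dimethylcyclohex-1-en-1-yl trifluoromethanesulfonate | CC(C)(C)[Si](c1ccccc1)(c1ccccc1)OC/C=C(/CCO)CC1=C(OS(=O)(=O)C(F)(F)F)C(C)(C)CCC1 | intermediate
12 | 2-[(2E)-4-[(tert-butyldiphenylsilyl)oxy]-2-(2-iodoethyl)but-2-en-1-yl]-6,6-dimethylcyclohex-1-en-1-yl trifluoromethanesulfonate | CC(C)(C)[Si](c1ccccc1)(c1ccccc1)OC/C=C(/CCI)CC1=C(OS(=O)(=O)C(F)(F)F)C(C)(C)CCC1 | intermediate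
13 | iodo{(3E)-5-[(tert-butyldiphenylsilyl)oxy]-3-[(3,3-dimethyl-2-{[(trifluoromethyl)sulfonyl]oxy}cyclohex-1-en-1-yl)methyl]pent-3-en-1-yl}zinc (formed in the flask) | CC(C)(C)[Si](c1ccccc1)(c1ccccc1)OC/C=C(/CC[Zn]I)CC1=C(OS(=O)(=O)C(F)(F)F)C(C)(C)CCC1 | intermediate
14 | tert-butyl{2-[(2Z)-5,5-dimethyl-3,4,5,6,7,8-hexahydronaphthalen-2(1H)-ylidene]ethoxy}diphenylsilane | CC(C)(C)[Si](c1ccccc1)(c1ccccc1)OC/C=C1/CCC2=C(CCCC2(C)C)C1 | intermediate
15 | 2-[(2Z)-5,5-dimethyl-3,4,5,6,7,8-hexahydronaphthalen-2(1H)-ylidene]ethan-1-ol | OC/C=C1/CCC2=C(CCCC2(C)C)C1 | intermediate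
16 | 5-({2-[(2Z)-5,5-dimethyl-3,4,5,6,7,8-hexahydronaphthalen-2(1H)-ylidene]ethyl}sulfanyl)-1-phenyl-1H-tetrazole | c1ccc(cc1)-n1nnnc1SC/C=C1/CCC2=C(CCCC2(C)C)C1 | intermediate
17 | 5-({2-[(2Z)-5,5-dimethyl-3,4,5,6,7,8-hexahydronaphthalen-2(1H)-ylidene]ethyl}sulfonyl)-1-phenyl-1H-tetrazole | O=S(=O)(C/C=C1/CCC2=C(CCCC2(C)C)C1)c1nnnn1-c1ccccc1 | intermediate
18 | geranyl acetate, (2E)-3,7-dimethylocta-2,6-dien-1-yl acetate | CC(C)=CCC/C(C)=C/COC(C)=O | starting material
19 | (2E)-3-methyl-6-oxohex-2-en-1-yl acetate | O=CCC/C(C)=C/COC(C)=O | intermediate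
20 | cis-but-2-ene | C/C=C\C | starting material
21 | (2E,6R,7R)-6-hydroxy-3,7-dimethylnona-2,8-dien-1-yl acetate | C=C[C@@H](C)[C@H](O)CC/C(C)=C/COC(C)=O | intermediate
22 | (2E,6R,7R)-6-[(methanesulfonyl)oxy]-3,7-dimethylnona-2,8-dien-1-yl acetate | C=C[C@@H](C)[C@H](OS(C)(=O)=O)CC/C(C)=C/COC(C)=O | intermediate
23 | (3R,4R,7E)-9-hydroxy-3,7-dimethylnona-1,7-dien-4-yl methanesulfonate | C=C[C@@H](C)[C@H](OS(C)(=O)=O)CC/C(C)=C/CO | intermediate
24 | (3R,4R)-6-[(2S,3S)-3-(hydroxymethyl)-2-methyloxiran-2-yl]-3-methylhex-1-en-4-yl methanesulfonate | C=C[C@@H](C)[C@H](OS(C)(=O)=O)CC[C@@](C)([C@@H]1CO)O1 | intermediate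
25 | (3R,4R,7R,8S)-7-hydroperoxy-8,9-dihydroxy-3,7-dimethylnon-1-en-4-yl methanesulfonate (formed in the flask) | C=C[C@@H](C)[C@H](OS(C)(=O)=O)CC[C@](C)([C@@H](O)CO)OO | intermediate
26 | (1S)-1-{(3R,6S)-6-[(2R)-but-3-en-2-yl]-3-methyl-1,2-dioxan-3-yl}ethane-1,2-diol | C=C[C@@H](C)[C@@H]1CC[C@](C)([C@@H](O)CO)OO1 | intermediate
27 | (2S)-2-{(3S,6R)-6-[(1S)-1,2-dihydroxyethyl]-6-methyl-1,2-dioxan-3-yl}propanal (formed in the flask) | O=C[C@@H](C)[C@@H]1CC[C@](C)([C@@H](O)CO)OO1 | intermediate
28 | (2S)-2-{(3S,6R)-6-[(1S)-1,2-dihydroxyethyl]-6-methyl-1,2-dioxan-3-yl}propanoic acid | C[C@H](C(=O)O)[C@@H]1CC[C@](C)([C@@H](O)CO)OO1 | intermediate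
29 | methyl (2S)-2-{(3S,6R)-6-[(1S)-1,2-dihydroxyethyl]-6-methyl-1,2-dioxan-3-yl}propanoate | C[C@H](C(=O)OC)[C@@H]1CC[C@](C)([C@@H](O)CO)OO1 | intermediate
30 | methyl (2S)-2-[(3S,6R)-6-formyl-6-methyl-1,2-dioxan-3-yl]propanoate | C[C@H](C(=O)OC)[C@@H]1CC[C@](C)(C=O)OO1 | intermediate
31 | methyl (2S)-2-{(3S,6R)-6-[(1E,3Z)-3-(5,5-dimethyl-3,4,5,6,7,8-hexahydronaphthalen-2(1H)-ylidene)prop-1-en-1-yl]-6-methyl-1,2-dioxan-3-yl}propanoate | C[C@H](C(=O)OC)[C@@H]1CC[C@](C)(/C=C/C=C2/CCC3=C(CCCC3(C)C)C2)OO1 | intermediate
32 | methyl (2S)-2-{(3S,6S)-6-[(3Z)-3-(5,5-dimethyl-3,4,5,6,7,8-hexahydronaphthalen-2(1H)-ylidene)propyl]-6-methyl-1,2-dioxan-3-yl}propanoate | C[C@H](C(=O)OC)[C@@H]1CC[C@](C)(CC/C=C2/CCC3=C(CCCC3(C)C)C2)OO1 | intermediate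
33 | (2S)-2-{(3S,6S)-6-[(3Z)-3-(5,5-dimethyl-3,4,5,6,7,8-hexahydronaphthalen-2(1H)-ylidene)propyl]-6-methyl-1,2-dioxan-3-yl}propanoic acid | C[C@H](C(=O)O)[C@@H]1CC[C@](C)(CC/C=C2/CCC3=C(CCCC3(C)C)C2)OO1 | target

## Step count and least certain steps

Total: 24 steps. Longest linear sequence: 15 steps (steps 1–12, then 22–24). The peroxide branch (steps 13–21) is 9 steps and joins at step 22.

**Step 9 (key step).** Oxidative addition into the tetrasubstituted triflate next to the gem-dimethyl carbon may be slow. The alkylzinc could then be lost by protonation, or β-hydride elimination could overtake reductive elimination after transmetalation. At higher concentration intermolecular coupling would compete. Fallback: setting out from 12, copper-catalysed borylation of the primary iodide (CuI, PPh3, LiOMe, B2pin2, DMF, rt) would give the pinacol boronate F1. KHF2 in MeOH/H2O would convert it into the potassium trifluoroborate F2, an air-stable nucleophile that releases boron slowly. Intramolecular Suzuki–Miyaura coupling with the enol triflate (Pd(dppf)Cl2, Cs2CO3, THF/H2O, 80 °C) would then close the same C4–C4a bond and return to 14.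

**Step 18.** Two processes threaten it. The first is loss of stereochemical fidelity at the tertiary carbon if the epoxide opens with carbocation character, or rearrangement of the epoxide to a carbonyl compound. The second, in the base stage, is elimination of the mesylate towards the allylic hydrogen or fragmentation of the β-hydroxy hydroperoxide. Fallback: the two C–O bond formations exchange roles. Setting out from 24, the mesylate would be displaced with inversion by hydrogen peroxide under basic conditions (50% H2O2, CsOH·H2O, DMF, 0 °C) to give the secondary hydroperoxide F3. Camphorsulfonic acid in CH2Cl2 would then induce 6-exo opening of the epoxide at its tertiary carbon, with inversion enforced by the tether, and return to 26.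

**Step 22.** The β-alkoxide formed on addition sits next to the peroxide carbon and may fragment (C–C and O–O cleavage) before the Smiles rearrangement. Base may also attack H–C3 (Kornblum–DeLaMare cleavage), or the allylic sulfonyl anion may self-condense before it meets the hindered aldehyde. Fallback: a Wittig union, which passes through an oxaphosphetane and no free alkoxide. Setting out from 15, Appel bromination (CBr4, PPh3, 0 °C) would give the allylic bromide F4, and PPh3 in MeCN the phosphonium bromide F5. Its ylide (KN(SiMe3)2, THF, −78 °C) would be condensed with 30 to return to 31.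

**Step 24.** Enolisation at C2 by hydroxide would cause epimerisation or β-elimination that opens the dioxane, and base attack at H–C3 is also possible. Fallback: the acid is never esterified. Setting out from 28, NaIO4 cleavage would give the formyl acid F6. After conversion into its potassium carboxylate with one equivalent of KN(SiMe3)2 at −78 °C, it would be added to the anion of 17 to give the diene acid F7. Diimide reduction as in step 23 would then return directly to 33.

## Further compounds

F1 | step 9 | 2-[(2Z)-4-[(tert-butyldiphenylsilyl)oxy]-2-[2-(4,4,5,5-tetramethyl-1,3,2-dioxaborolan-2-yl)ethyl]but-2-en-1-yl]-6,6-dimethylcyclohex-1-en-1-yl trifluoromethanesulfonate | CC(C)(C)[Si](c1ccccc1)(c1ccccc1)OC/C=C(/CCB1OC(C)(C)C(C)(C)O1)CC1=C(OS(=O)(=O)C(F)(F)F)C(C)(C)CCC1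
F2 | step 9 | potassium {(3Z)-5-[(tert-butyldiphenylsilyl)oxy]-3-[(3,3-dimethyl-2-{[(trifluoromethyl)sulfonyl]oxy}cyclohex-1-en-1-yl)methyl]pent-3-en-1-yl}trifluoroborate | CC(C)(C)[Si](c1ccccc1)(c1ccccc1)OC/C=C(/CC[B-](F)(F)F)CC1=C(OS(=O)(=O)C(F)(F)F)C(C)(C)CCC1.[K+]
F3 | step 18 | [(2S,3S)-3-[(3S,4R)-3-hydroperoxy-4-methylhex-5-en-1-yl]-3-methyloxiran-2-yl]methanol | C=C[C@@H](C)[C@@H](OO)CC[C@@](C)([C@@H]1CO)O1
F4 | step 22 | (2Z)-2-(2-bromoethylidene)-5,5-dimethyl-1,2,3,4,5,6,7,8-octahydronaphthalene | BrC/C=C1/CCC2=C(CCCC2(C)C)C1
F5 | step 22 | {2-[(2Z)-5,5-dimethyl-3,4,5,6,7,8-hexahydronaphthalen-2(1H)-ylidene]ethyl}triphenylphosphonium bromide | [Br-].C(/C=C1/CCC2=C(CCCC2(C)C)C1)[P+](c1ccccc1)(c1ccccc1)c1ccccc1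
F6 | step 24 | (2S)-2-[(3S,6R)-6-formyl-6-methyl-1,2-dioxan-3-yl]propanoic acid | C[C@H](C(=O)O)[C@@H]1CC[C@](C)(C=O)OO1
F7 | step 24 | (2S)-2-{(3S,6R)-6-[(1E,3Z)-3-(5,5-dimethyl-3,4,5,6,7,8-hexahydronaphthalen-2(1H)-ylidene)prop-1-en-1-yl]-6-methyl-1,2-dioxan-3-yl}propanoic acid | C[C@H](C(=O)O)[C@@H]1CC[C@](C)(/C=C/C=C2/CCC3=C(CCCC3(C)C)C2)OO1
A1 | alternative 1 | acetonide of 1-methyl-2,3-dioxabicyclo[2.2.2]oct-5-ene-7,8-diol, peroxide bridge anti to the dioxolane | [C@@H]12C=C[C@@](C)(OO1)[C@@H]3OC(C)(C)O[C@H]23
A2 | alternative 1 | acetonide of cis-3-methylcyclohexa-3,5-diene-1,2-diol in the enantiomeric form that A1 requires (mirror image of the acetonide of A3) | CC1=CC=C[C@H]2OC(C)(C)O[C@@H]12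
A3 | alternative 1 | (1S,2R)-3-methylcyclohexa-3,5-diene-1,2-diol | CC1=CC=C[C@H](O)[C@@H]1O
A4 | alternative 1 | (3S,6R)-6-methyl-1,2-dioxane-3,6-dicarbaldehyde | O=C[C@@H]1CC[C@](C)(C=O)OO1
A5 | alternative 2 | methyl ester of the target, identical with 32 | C[C@H](C(=O)OC)[C@@H]1CC[C@](C)(CC/C=C2/CCC3=C(CCCC3(C)C)C2)OO1
A6 | alternative 2 | [2-(but-3-yn-1-yl)-3,3-dimethylcyclohex-1-en-1-yl]methyl acetate | CC(=O)OCC1=C(CCC#C)C(C)(C)CCC1
A7 | alternative 2 | methyl (2S)-2-{(3S,6S)-6-[2-(9-borabicyclo[3.3.1]nonan-9-yl)ethyl]-6-methyl-1,2-dioxan-3-yl}propanoate | C[C@H](C(=O)OC)[C@@H]1CC[C@](C)(CCB2C3CCCC2CCC3)OO1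
A8 | alternative 3 | (6S)-6-{2-[(tert-butyldiphenylsilyl)oxy]ethyl}-3-ethoxy-6-methyl-3,6-dihydro-1,2-dioxine (either C3 epimer) | CCOC1C=C[C@](C)(CCO[Si](c2ccccc2)(c2ccccc2)C(C)(C)C)OO1
A9 | alternative 3 | tert-butyl{[(3S)-3-[(1-ethoxyprop-2-en-1-yl)peroxy]-3-methylpent-4-en-1-yl]oxy}diphenylsilane | C=C[C@](C)(CCO[Si](c1ccccc1)(c1ccccc1)C(C)(C)C)OOC(OCC)C=C
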